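Ring B, the benzene ring of the chroman, is a resorcinol: oxygens sit on C7′ and C8a′, C4a′ carries the prenyl-derived CH2 and C5′ carries C2 of the benzofuran. That 1,3-dioxygenated, 4,5-disubstituted pattern is the aromatised form of a cyclohexane-1,3-dione, so the ring is made from open-chain carbons: an α-prenyl enone whose β-carbon bears the finished benzofuran is annulated with dimethyl malonate. One operation forms C5′–C6′ (Michael) and C7′–C8′ (Claisen) and fixes the prenyl group ortho to the biaryl bond with a single flanking oxygen. Decarboxylation, dehydrogenation and acid then give the chroman and the free phenols.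

Key step: step 10

Remarks on the chemistry (assumptions and design choices)
- Benzofuran atoms carry plain locants, chroman atoms primed locants. Ar = 4,6-bis(methoxymethoxy)-7-(2-methylbut-3-en-2-yl)-1-benzofuran-2-yl. The target has no stereocentre; 15 and 18–23 are racemic.
- The 1,1-dimethylallyl group is installed by Claisen rearrangement from O6 of the preformed benzofuran. From the phenol that later becomes the furan oxygen, the free para carbon (C5) would be open to a following Cope shift, which would put a normal prenyl group on the wrong carbon. Para to O6 lies the ring-fusion carbon C3a, so this path is closed.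
- The enone is made by Horner–Wadsworth–Emmons olefination. The corresponding acyl-stabilised ylide would have to come from alkylation of acetonylidenetriphenylphosphorane, which is prone to O-alkylation.
- 19 and 20 are drawn as all-trans triketo tautomers although they should exist largely as enols. 23 is drawn as the diene from deprotonation of the ring CH2; the regioisomer from deprotonation at the prenyl-bearing carbon would give the same arene in step 13.

Step 1
Reactants: 1 2,4,6-trihydroxybenzaldehyde; 2 3-methylbut-2-en-1-ol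
Product: 3 2,6-dihydroxy-4-[(3-methylbut-2-en-1-yl)oxy]benzaldehyde
Conditions: PPh3, DIAD, THF, 0 °C → rt
Reagents that add atoms: none
Why: Mitsunobu etherification should select the 4-hydroxyl, the most acidic phenol and the only one not hydrogen-bonded to the formyl group, and gives the O-prenyl ether without the C-alkylation that basic prenyl halide conditions provoke in phloroglucinols.

Step 2
Reactants: 3 2,6-dihydroxy-4-[(3-methylbut-2-en-1-yl)oxy]benzaldehyde
Product: 4 2-hydroxy-6-(methoxymethoxy)-4-[(3-methylbut-2-en-1-yl)oxy]benzaldehyde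
Conditions: MOMCl (1.1 equiv), iPr2NEt, CH2Cl2, 0 °C
Reagents that add atoms: chloromethyl methyl ether, COCCl
Why: Williamson-type acetalisation caps one of the two equivalent ortho hydroxyls, after which the remaining one is held in a strong hydrogen bond to the aldehyde and resists a second alkylation.

Step 3
Reactants: 4 2-hydroxy-6-(methoxymethoxy)-4-[(3-methylbut-2-en-1-yl)oxy]benzaldehyde; 5 methyl bromoacetate
Product: 7 methyl 4-(methoxymethoxy)-6-[(3-methylbut-2-en-1-yl)oxy]-1-benzofuran-2-carboxylate, via aryloxyacetate 6 (not isolated)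
Conditions: K2CO3, DMF, 90 °C
Reagents that add atoms: none
Why: O-alkylation of the unhindered phenol, then intramolecular aldol condensation of the ester enolate onto the neighbouring aldehyde with loss of water (Rap–Stoermer-type annulation), is the standard route from salicylaldehydes to benzofuran-2-carboxylates.

Step 4
Reactants: 7 methyl 4-(methoxymethoxy)-6-[(3-methylbut-2-en-1-yl)oxy]-1-benzofuran-2-carboxylate
Product: 9 methyl 6-hydroxy-4-(methoxymethoxy)-7-(2-methylbut-3-en-2-yl)-1-benzofuran-2-carboxylate, via silyl ether 8 (not isolated)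
Conditions: MeC(OSiMe3)=NSiMe3, PhNEt2, 190 °C; then K2CO3 (cat.), MeOH, rt
Reagents that add atoms: none
Why: The aromatic Claisen rearrangement delivers the allyl unit inverted, as the 1,1-dimethylallyl group, to an ortho carbon; the para position is the ring-fusion carbon C3a, so no Cope shift can follow; C7 should be preferred over C5 because the C6–C7 bond has the higher π-bond order in benzofuran (the angular preference of 7-allyloxycoumarins and 2-naphthyl allyl ethers) and because C5 is crowded by the 4-OMOM group; and in-situ silylation keeps the new phenol from adding thermally to the vinyl group until methanolysis frees it.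

Step 5
Reactants: 9 methyl 6-hydroxy-4-(methoxymethoxy)-7-(2-methylbut-3-en-2-yl)-1-benzofuran-2-carboxylate
Product: 10 methyl 4,6-bis(methoxymethoxy)-7-(2-methylbut-3-en-2-yl)-1-benzofuran-2-carboxylate
Conditions: NaH, MOMCl, DMF, 0 °C → rt
Reagents that add atoms: chloromethyl methyl ether, COCCl
Why: Williamson etherification of the sodium phenoxide with the small, very reactive MOMCl should tolerate the neighbouring quaternary carbon.

Step 6
Reactants: 10 methyl 4,6-bis(methoxymethoxy)-7-(2-methylbut-3-en-2-yl)-1-benzofuran-2-carboxylate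
Product: 11 [4,6-bis(methoxymethoxy)-7-(2-methylbut-3-en-2-yl)-1-benzofuran-2-yl]methanol
Conditions: LiAlH4, THF, 0 °C; then H2O, aq NaOH
Reagents that add atoms: none
Why: Hydride reduction of the ester leaves the MOM acetals, the isolated alkene and the benzofuran untouched.

Step 7
Reactants: 11 [4,6-bis(methoxymethoxy)-7-(2-methylbut-3-en-2-yl)-1-benzofuran-2-yl]methanol
Product: 12 4,6-bis(methoxymethoxy)-7-(2-methylbut-3-en-2-yl)-1-benzofuran-2-carbaldehyde
Conditions: MnO2, CH2Cl2, rt
Reagents that add atoms: none
Why: MnO2 oxidises the benzylic-type (furan-2-yl)methanol selectively to the aldehyde without over-oxidation.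

Step 8
Reactants: 13 dimethyl (2-oxopropyl)phosphonate; 14 1-bromo-3-methylbut-2-ene
Product: 15 dimethyl (6-methyl-2-oxohept-5-en-3-yl)phosphonate (racemic)
Conditions: NaH, THF, 0 °C; then 14, rt
Reagents that add atoms: none
Why: C-alkylation of the sodium salt of a β-ketophosphonate at its doubly activated carbon with an allylic bromide is a reliable enolate alkylation.

Step 9
Reactants: 12 4,6-bis(methoxymethoxy)-7-(2-methylbut-3-en-2-yl)-1-benzofuran-2-carbaldehyde; 15 dimethyl (6-methyl-2-oxohept-5-en-3-yl)phosphonate
Product: 16 (3E)-3-(Ar-methylidene)-6-methylhept-5-en-2-one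
Conditions: NaH, THF, 0 °C; then 12, 0 → 65 °C
Reagents that add atoms: none
Why: Horner–Wadsworth–Emmons olefination places the trisubstituted C=C between the aldehyde carbon and the prenyl-bearing carbon without regiochemical ambiguity; the E isomer (benzofuranyl trans to acetyl) is expected to predominate, and the geometry does not matter for step 10.

Step 10
Reactants: 16 (3E)-3-(Ar-methylidene)-6-methylhept-5-en-2-one; 17 dimethyl malonate
Product: 19 methyl rac-(all-trans)-2-Ar-3-(3-methylbut-2-en-1-yl)-4,6-dioxocyclohexane-1-carboxylate, via Michael adduct 18 (not isolated)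
Conditions: NaOMe (2.2 equiv), 17 (2 equiv), MeOH, reflux; then AcOH, 0 °C
Reagents that add atoms: none
Why: Sodium dimethyl malonate adds reversibly to the benzofuranyl-bearing β-carbon of the enone (C5′–C6′), proton transfer gives the methyl-ketone enolate, and its carbon (C8′) attacks a malonate ester carbonyl (C7′) with loss of methoxide. The closest known reaction type is the base-mediated [3+3] Michael–Claisen condensation of arylidene ketones, α-alkyl ones included, with malonic esters to 5-arylcyclohexane-1,3-dione carboxylates. The one ring closure is a 6-(enolendo)-exo-trig acyl substitution of the Dieckmann type. The three sp3 centres arise under equilibrating conditions and should settle all-equatorial (all-trans), but they are erased on aromatisation, so no stereocontrol is required. The selectivity needed is regiochemical and is fixed by the connectivity of 16: the α-carbon is fully substituted, so malonate can only attack the β-carbon, and only the methyl group can close a six-membered ring. Deprotonation of the cyclic β-dicarbonyl product by methoxide makes the sequence irreversible and pulls the hindered, electronically deactivated Michael equilibrium forward, which is why excess base and malonate are used.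

Step 11
Reactants: 19 methyl rac-(all-trans)-2-Ar-3-(3-methylbut-2-en-1-yl)-4,6-dioxocyclohexane-1-carboxylate
Product: 21 rac-trans-5-Ar-4-(3-methylbut-2-en-1-yl)cyclohexane-1,3-dione, via keto acid 20 (not isolated)
Conditions: NaOH, H2O/MeOH, 70 °C; then AcOH to pH 4–5, 60 °C
Reagents that add atoms: none
Why: Saponification followed by decarboxylation of the β-keto acid through the usual cyclic transition state proceeds on mild acidification, acetic acid being strong enough for this but not for MOM cleavage or alkene protonation.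

Step 12
Reactants: 21 rac-trans-5-Ar-4-(3-methylbut-2-en-1-yl)cyclohexane-1,3-dione
Product: 23 rac-trans-5-Ar-6-(3-methylbut-2-en-1-yl)-1,3-bis[(trimethylsilyl)oxy]cyclohexa-1,3-diene, via silyl enol ether 22 (not isolated)
Conditions: Me3SiCl, Et3N, THF, 0 °C → rt, filter under Ar; then LiN(iPr)2, THF, −78 °C; Me3SiCl, −78 → 0 °C
Reagents that add atoms: chlorotrimethylsilane, C[Si](C)(C)Cl
Why: O-silylation of the enolised dione gives the silyl vinylogous ester, and deprotonation at the unhindered ring CH2 followed by a second O-silylation gives the 1,3-bis(silyloxy)diene, the stepwise enol silylation used for β-dicarbonyl compounds.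

Step 13
Reactants: 23 rac-trans-5-Ar-6-(3-methylbut-2-en-1-yl)-1,3-bis[(trimethylsilyl)oxy]cyclohexa-1,3-diene
Product: 25 5-Ar-4-(3-methylbut-2-en-1-yl)benzene-1,3-diol, via bis(silyl) ether 24 (not isolated)
Conditions: DDQ (1.05 equiv), 2,4,6-collidine, PhMe, 0 °C; filter; then K2CO3 (cat.), MeOH, rt
Reagents that add atoms: none
Why: DDQ dehydrogenation of a silyl dienol ether: hydride abstraction from the ring CH that bears the benzofuran (allylic to the diene) gives a cation stabilised by both silyloxy groups, loss of the adjacent proton to collidine aromatises the ring, and methanolysis cleaves the aryl silyl ethers.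

Step 14
Reactants: 25 5-Ar-4-(3-methylbut-2-en-1-yl)benzene-1,3-diol
Product: 27 2-(7-hydroxy-2,2-dimethyl-3,4-dihydro-2H-chromen-5-yl)-7-(2-methylbut-3-en-2-yl)-1-benzofuran-4,6-diol, via tetraphenol 26 (not isolated)
Conditions: TsOH·H2O (cat.), MeOH, 40 °C; then solvent switch to ClCH2CH2Cl, 60 °C
Reagents that add atoms: none
Why: Acid-catalysed acetal exchange with methanol removes both MOM groups, then protonation of the trisubstituted prenyl alkene to a tertiary cation and capture by the only ortho hydroxyl closes the 2,2-dimethylchroman (Markovnikov hydroalkoxylation, 6-endo), while the far less basic monosubstituted alkene of the 1,1-dimethylallyl group should survive.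

Compound list
1 | 2,4,6-trihydroxybenzaldehyde | O=Cc1c(O)cc(O)cc1O | starting material
2 | 3-methylbut-2-en-1-ol | CC(C)=CCO | starting material
3 | 2,6-dihydroxy-4-[(3-methylbut-2-en-1-yl)oxy]benzaldehyde | O=Cc1c(O)cc(OCC=C(C)C)cc1O | intermediate
4 | 2-hydroxy-6-(methoxymethoxy)-4-[(3-methylbut-2-en-1-yl)oxy]benzaldehyde | COCOc1cc(OCC=C(C)C)cc(O)c1C=O | intermediate
5 | methyl bromoacetate | COC(=O)CBr | starting material
6 | methyl 2-{2-formyl-3-(methoxymethoxy)-5-[(3-methylbut-2-en-1-yl)oxy]phenoxy}acetate | COC(=O)COc1cc(OCC=C(C)C)cc(OCOC)c1C=O | intermediate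
7 | methyl 4-(methoxymethoxy)-6-[(3-methylbut-2-en-1-yl)oxy]-1-benzofuran-2-carboxylate | COC(=O)c1cc2c(OCOC)cc(OCC=C(C)C)cc2o1 | intermediate
8 | methyl 4-(methoxymethoxy)-7-(2-methylbut-3-en-2-yl)-6-[(trimethylsilyl)oxy]-1-benzofuran-2-carboxylate | COC(=O)c1cc2c(OCOC)cc(O[Si](C)(C)C)c(C(C)(C)C=C)c2o1 | intermediate
9 | methyl 6-hydroxy-4-(methoxymethoxy)-7-(2-methylbut-3-en-2-yl)-1-benzofuran-2-carboxylate | COC(=O)c1cc2c(OCOC)cc(O)c(C(C)(C)C=C)c2o1 | intermediate
10 | methyl 4,6-bis(methoxymethoxy)-7-(2-methylbut-3-en-2-yl)-1-benzofuran-2-carboxylate | COC(=O)c1cc2c(OCOC)cc(OCOC)c(C(C)(C)C=C)c2o1 | intermediate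
11 | [4,6-bis(methoxymethoxy)-7-(2-methylbut-3-en-2-yl)-1-benzofuran-2-yl]methanol | OCc1cc2c(OCOC)cc(OCOC)c(C(C)(C)C=C)c2o1 | intermediate
12 | 4,6-bis(methoxymethoxy)-7-(2-methylbut-3-en-2-yl)-1-benzofuran-2-carbaldehyde | O=Cc1cc2c(OCOC)cc(OCOC)c(C(C)(C)C=C)c2o1 | intermediate
13 | dimethyl (2-oxopropyl)phosphonate | CC(=O)CP(=O)(OC)OC | starting material
14 | 1-bromo-3-methylbut-2-ene | CC(C)=CCBr | starting material
15 | dimethyl (6-methyl-2-oxohept-5-en-3-yl)phosphonate (racemic) | CC(=O)C(CC=C(C)C)P(=O)(OC)OC | intermediate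
16 | (3E)-3-{[4,6-bis(methoxymethoxy)-7-(2-methylbut-3-en-2-yl)-1-benzofuran-2-yl]methylidene}-6-methylhept-5-en-2-one | CC(=O)/C(CC=C(C)C)=C/c1cc2c(OCOC)cc(OCOC)c(C(C)(C)C=C)c2o1 | intermediate
17 | dimethyl malonate | COC(=O)CC(=O)OC | starting material
18 | dimethyl 2-{2-acetyl-1-[4,6-bis(methoxymethoxy)-7-(2-methylbut-3-en-2-yl)-1-benzofuran-2-yl]-5-methylhex-4-en-1-yl}propanedioate (racemic, both diastereomers) | COC(=O)C(C(=O)OC)C(c1cc2c(OCOC)cc(OCOC)c(C(C)(C)C=C)c2o1)C(CC=C(C)C)C(C)=O | intermediate
19 | methyl rac-(all-trans)-2-[4,6-bis(methoxymethoxy)-7-(2-methylbut-3-en-2-yl)-1-benzofuran-2-yl]-3-(3-methylbut-2-en-1-yl)-4,6-dioxocyclohexane-1-carboxylate | COC(=O)[C@@H]1C(=O)CC(=O)[C@H](CC=C(C)C)[C@H]1c1cc2c(OCOC)cc(OCOC)c(C(C)(C)C=C)c2o1 | intermediate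
20 | rac-(all-trans)-2-[4,6-bis(methoxymethoxy)-7-(2-methylbut-3-en-2-yl)-1-benzofuran-2-yl]-3-(3-methylbut-2-en-1-yl)-4,6-dioxocyclohexane-1-carboxylic acid | OC(=O)[C@@H]1C(=O)CC(=O)[C@H](CC=C(C)C)[C@H]1c1cc2c(OCOC)cc(OCOC)c(C(C)(C)C=C)c2o1 | intermediate
21 | rac-trans-5-[4,6-bis(methoxymethoxy)-7-(2-methylbut-3-en-2-yl)-1-benzofuran-2-yl]-4-(3-methylbut-2-en-1-yl)cyclohexane-1,3-dione | C1C(=O)CC(=O)[C@H](CC=C(C)C)[C@H]1c1cc2c(OCOC)cc(OCOC)c(C(C)(C)C=C)c2o1 | intermediate
22 | rac-trans-5-[4,6-bis(methoxymethoxy)-7-(2-methylbut-3-en-2-yl)-1-benzofuran-2-yl]-6-(3-methylbut-2-en-1-yl)-3-[(trimethylsilyl)oxy]cyclohex-2-en-1-one | C1C(O[Si](C)(C)C)=CC(=O)[C@H](CC=C(C)C)[C@H]1c1cc2c(OCOC)cc(OCOC)c(C(C)(C)C=C)c2o1 | intermediate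
23 | rac-trans-5-[4,6-bis(methoxymethoxy)-7-(2-methylbut-3-en-2-yl)-1-benzofuran-2-yl]-6-(3-methylbut-2-en-1-yl)-1,3-bis[(trimethylsilyl)oxy]cyclohexa-1,3-diene | C1=C(O[Si](C)(C)C)C=C(O[Si](C)(C)C)[C@H](CC=C(C)C)[C@H]1c1cc2c(OCOC)cc(OCOC)c(C(C)(C)C=C)c2o1 | intermediate
24 | 2-{2-(3-methylbut-2-en-1-yl)-3,5-bis[(trimethylsilyl)oxy]phenyl}-4,6-bis(methoxymethoxy)-7-(2-methylbut-3-en-2-yl)-1-benzofuran | C[Si](C)(C)Oc1cc(O[Si](C)(C)C)c(CC=C(C)C)c(-c2cc3c(OCOC)cc(OCOC)c(C(C)(C)C=C)c3o2)c1 | intermediate
25 | 5-[4,6-bis(methoxymethoxy)-7-(2-methylbut-3-en-2-yl)-1-benzofuran-2-yl]-4-(3-methylbut-2-en-1-yl)benzene-1,3-diol | Oc1cc(O)c(CC=C(C)C)c(-c2cc3c(OCOC)cc(OCOC)c(C(C)(C)C=C)c3o2)c1 | intermediate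
26 | 2-[3,5-dihydroxy-2-(3-methylbut-2-en-1-yl)phenyl]-7-(2-methylbut-3-en-2-yl)-1-benzofuran-4,6-diol | Oc1cc(O)c(CC=C(C)C)c(-c2cc3c(O)cc(O)c(C(C)(C)C=C)c3o2)c1 | intermediate
27 | 2-(7-hydroxy-2,2-dimethyl-3,4-dihydro-2H-chromen-5-yl)-7-(2-methylbut-3-en-2-yl)-1-benzofuran-4,6-diol (achiral) | C=CC(C)(C)c1c(O)cc(O)c2cc(-c3cc(O)cc4c3CCC(C)(C)O4)oc12 | target

Total step count: 14. Longest linear sequence: 13 (steps 1–7 and 9–14); step 8 is a one-step side branch.

Steps most likely to fail

Step 10. The conjugate addition may stall: the β-carbon is deactivated by the electron-rich benzofuran and shielded by the α-prenyl group, so retro-Michael fragmentation and self-condensation of the methyl ketone could outrun ring closure. The fallback sets out from aldehyde 12 and reverses the order of bond formation. Knoevenagel condensation of 12 with dimethyl malonate 17 (piperidine, AcOH, PhMe, azeotropic removal of water) gives dimethyl 2-(Ar-methylidene)propanedioate F1, a much stronger acceptor than 16. The internal lithium enolate of 6-methylhept-5-en-2-one is released with MeLi (THF, 0 °C) from trimethyl[(6-methylhepta-2,5-dien-2-yl)oxy]silane F2. F2 is made from the commercial ketone with Me3SiCl, NaI and Et3N in MeCN, equilibrating conditions that favour the more substituted enol ether. The enolate adds to F1 at −78 °C through its C3 and gives, after protonation, Michael adduct 18, where the fallback rejoins the route. NaOMe in MeOH then closes 18 to 19 by the same Claisen condensation.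

Step 13. The quinone may over-oxidise: electron transfer from the electron-rich benzofuran, or hydride abstraction at the benzylic CH2 of the prenyl group once the ring is aromatic, could compete, and the diene may be protodesilylated before it is oxidised. The fallback sets out from diene 23 and replaces hydride abstraction by organopalladium chemistry (Saegusa–Ito oxidation). Pd(OAc)2 (1 equiv) in MeCN at rt exchanges silicon for palladium at the unsubstituted enol ether carbon. The only β-hydrogen available is the one on the benzofuranyl-bearing carbon, so syn β-hydride elimination and tautomerisation of the dienone give 5-Ar-4-(3-methylbut-2-en-1-yl)-3-[(trimethylsilyl)oxy]phenol F3, with zerovalent palladium precipitating. K2CO3 in MeOH converts F3 to resorcinol 25.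

Step 14. Chemoselectivity between the two alkenes may be lost. The vinyl group of the 1,1-dimethylallyl unit could be protonated and captured by the freed C6 hydroxyl (dihydrofuran formation), or the prenyl cation could be captured by solvent rather than by the phenol. The fallback sets out from resorcinol 25, with both MOM groups still in place, and closes the chroman without Brønsted acid activation of an alkene. N-(Phenylselanyl)phthalimide with catalytic camphorsulfonic acid (CH2Cl2, −78 → 0 °C) attacks the more nucleophilic trisubstituted alkene, and the ortho hydroxyl opens the seleniranium ion at the tertiary carbon. This gives 5-Ar-2,2-dimethyl-3-(phenylselanyl)-3,4-dihydro-2H-chromen-7-ol F4 (racemic). Bu3SnH and AIBN (PhMe, 80 °C) remove selenium to give 5-Ar-2,2-dimethyl-3,4-dihydro-2H-chromen-7-ol F5. Dilute HCl in MeOH at rt, conditions under which neither alkene should be protonated, removes the MOM groups and gives target 27.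

Further compounds
F1 | step 10 | dimethyl 2-{[4,6-bis(methoxymethoxy)-7-(2-methylbut-3-en-2-yl)-1-benzofuran-2-yl]methylidene}propanedioate | COC(=O)C(=Cc1cc2c(OCOC)cc(OCOC)c(C(C)(C)C=C)c2o1)C(=O)OC
F2 | step 10 | trimethyl[(6-methylhepta-2,5-dien-2-yl)oxy]silane (E/Z mixture) | CC(O[Si](C)(C)C)=CCC=C(C)C
F3 | step 13 | 5-[4,6-bis(methoxymethoxy)-7-(2-methylbut-3-en-2-yl)-1-benzofuran-2-yl]-4-(3-methylbut-2-en-1-yl)-3-[(trimethylsilyl)oxy]phenol | Oc1cc(O[Si](C)(C)C)c(CC=C(C)C)c(-c2cc3c(OCOC)cc(OCOC)c(C(C)(C)C=C)c3o2)c1
F4 | step 14 | 5-[4,6-bis(methoxymethoxy)-7-(2-methylbut-3-en-2-yl)-1-benzofuran-2-yl]-2,2-dimethyl-3-(phenylselanyl)-3,4-dihydro-2H-chromen-7-ol (racemic) | CC1(C)Oc2cc(O)cc(-c3cc4c(OCOC)cc(OCOC)c(C(C)(C)C=C)c4o3)c2CC1[Se]c1ccccc1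
F5 | step 14 | 5-[4,6-bis(methoxymethoxy)-7-(2-methylbut-3-en-2-yl)-1-benzofuran-2-yl]-2,2-dimethyl-3,4-dihydro-2H-chromen-7-ol | CC1(C)CCc2c(O1)cc(O)cc2-c1cc2c(OCOC)cc(OCOC)c(C(C)(C)C=C)c2o1
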